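## The problem

1. Target 24 is a dearomatised, fully substituted phloroglucinol (ring A: C4a, C5, C5a, C9a, C10, C10a). Ring A is fused at C5a–C9a to a cis-2,3-dimethyldihydropyranone (ring B: C6 ketone, C7, C8, O9) and carries a 2-carboxy-1-phenylethyl group on C4a through the benzylic carbon C4. The atom numbers are those of the pyrano[3,2-g]chromene skeleton of lactone 22 and are kept for all tricyclic compounds and for 24.
2. There are five stereocentres in four separate places: the all-carbon quaternary C10 (S) with a prenyl and a lavandulyl group, the lavandulyl methine C2' (R), the benzylic C4 (R), and the cis pair C7 (S)/C8 (R).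
3. C10 is the hard one. Its two chains both begin with CH2 and differ only from the second carbon on, ring A is flat, and the nearest stereocentres (C2', C4, C8) are each three bonds away, so a reagent arriving from outside cannot be expected to tell the two faces apart.
4. The other centres are too far apart to control each other, and each needs its own source of chirality.
5. The cis pair is the kinetic, less stable arrangement and is lost under base through enolisation at C7 or retro-oxa-Michael opening. The three electron-rich alkenes close chromans on neighbouring phenol or enol OH groups under acid. C2' is allylic and racemises in any precursor that has a carbonyl group next to it.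
6. The feature that opens the problem lies in ring A. C10 stands para to the oxygen on C5. The group to be placed on it is an uninverted 3,3-dimethylallyl group, which is exactly what two successive [3,3] shifts of an O5 prenyl ether deliver. The path from O5 to C10 runs over C4a, the ring carbon that carries C4.
7. The carboxyl group can be closed on the oxygen of C10a to a six-membered lactone (ring C: O1, C2, C3, C4, C4a, C10a). This locks C4 with its phenyl group quasi-axial over one face of ring A, directly beside that path.

## Retrosynthesis

**24 to 22.** The carboxyl group is joined in thought to the enol oxygen on C10a (bond O1–C2), giving enol lactone 22. A free acid or an ester would leave C4 as a freely rotating substituent. Only ring closure fixes the phenyl group over one face. Closure on O5 instead would place the phenyl group on the other face. Compound 22 has no acidic group. The forward reaction is hydrolysis of an enol ester that is a vinylogous anhydride, so it needs only cold dilute base and must leave C7 alone.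

**22 to 20 through 21 (key step).**
- The bond C10–CH2(prenyl) is cut and the allyl unit is returned over C4a (blocked dienone 21) to O5, giving the flat aryl prenyl ether 20.
- Cutting C10–CH2(lavandulyl) instead would call for an unactivated, β-branched electrophile at a hindered carbon.
- A single ortho shift from the oxygen on C10a would need a tertiary 1,1-dimethylallyl ether between two substituents. With the lactone then closed on O5, the 4R phenyl group would lie on the very face where the prenyl group has to arrive.
- Ether 20 has no quaternary carbon and one stereocentre fewer, and it is an ordinary hexasubstituted benzene.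
- The forward reaction must run both shifts on the face opposite the phenyl group, start at C4a rather than C5a, and end on the dienone side of the equilibrium.

**20 to 18 and 19.** The bond O5–CH2 is cut. The 5-OH of 18 is the only free hydroxyl, so there is no site question. The forward etherification with alcohol 19 must be neutral, because base would epimerise C7 and open ring C.

**18 to 16 and 17 (from 9).** The sp2–sp3 bond C10–C1' is cut.
- Phenolate alkylation with 9 would be slow and would favour oxygen.
- An acylation–reduction or a reductive alkylation would put a carbonyl or quinone methide next to C2' and racemise it.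
- A cross-coupling leaves C2' untouched and brings the acid-sensitive diene in only after all acidic steps are over.
- Iodide 16 has no alkene and a single position where the halogen can sit.

**16 to 15 to 14.** Removal of iodine gives 15. Cutting O9–C8 opens ring B to enone 14.
- This cut creates C8 and C7 in one catalytic operation from a flat tigloyl group. Acylation with a preformed chiral hydroxy acid would need strong Lewis acid on a β-oxygenated acyl donor.
- The timing matters. In 14 the hydroxyl that has to add (7-OH in chromen-2-one numbering) stands next to an unsubstituted ring carbon, while its rival (5-OH) is flanked by C4a and C4.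
- The forward reaction must give the kinetic cis isomer and the 8R sense.

**14 to 12 and 13.** The bonds C4–C4a and O1–C2 are cut, a formal [3+3] annulation of a phenol with a cinnamoyl equivalent made from ynal 13.
- Ketone 12 has two equivalent free ring carbons and one unchelated hydroxyl between them. No regiochemical question arises, and the lactone forms on the oxygen para to the acyl group, as the key step needs.
- Doing the same annulation after ring B is closed would have to choose between two different ring carbons.
- The forward reaction sets C4 by catalyst control.

**12 to 10 and 11.** The aryl–acyl bond is cut. This is the only strongly acidic step, and it is placed first, on achiral phloroglucinol 10 and acid chloride 11.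

**9 to 8 to 7 to 4 and 5, and 4 to 1 and 2.** The iodide comes from alcohol 8, and 8 from imide 7 by reductive removal of the auxiliary. In 7 the bond C2'–CH2(prenyl) is cut. The extended enolate 6 of senecioyl imide 4 is alkylated at its α-carbon with 5, which creates C2' and the isopropenyl group together. Imide 4 comes from auxiliary 1 and acid chloride 2.

## Roads not taken

**Alternative 1: the most obvious route.** The same bond C10–CH2(prenyl) is cut, but between two molecules.
- Forward key step: the open aromatic acid A1 is deprotonated and alkylated with 5 in the biomimetic alkylative dearomatisation.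
- In A1 the benzylic group rotates freely and all stereocentres are three bonds from C10, so 24 and its C10 epimer A2 should form without preference, alongside O-alkylation at three oxygens.
- The strong base that is needed acts on the cis pair C7/C8.
- The chosen plan uses the same atoms but makes the delivery intramolecular and neutral, and it passes the allyl unit next to C4.

**Alternative 2: dearomatise first, on a symmetric ring.** Gem-dialkylation of 10 would give A3. There C10 is not yet a stereocentre, because the two halves of ring A are equivalent through enol exchange.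
- Forward key step: a carbene-catalysed annulation with 13 to enol lactone A4. It would create C4 and, by choosing one of the two equivalent ring carbons, C10 as well.
- The idea is short. The choice, however, rests on a catalyst sensing whether a prenyl or a lavandulyl group lies on the face it approaches, and the two groups look alike for the first two atoms.
- The unhindered enol oxygen para to C10 would react first, where the difference is not felt at all.
- Later closure of ring B would have to choose between two enol oxygens. The chosen plan replaces this remote recognition by a direct 1,2-contact.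

**Alternative 3: fold the lavandulyl chain back.** Closing its isopropenyl group on the neighbouring phenol oxygen gives chroman A5.
- Forward key step: a dearomative prenylation at the ring-fusion carbon. The entering group must be axial on the pyran ring and avoids a 1,3-diaxial contact with the C3 chain, giving A6 with good 1,3-control.
- The trans relation so obtained matches 24 only if the pyran ring sits on the oxygen that must later become O9 of ring B. The ring therefore has to be opened again.
- That opening is a contra-thermodynamic elimination of a tertiary enol ether toward the isopropenyl group. It competes with the isopropylidene isomer and with re-closure.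
- The plan adds steps after its key step and leaves C4 and ring B still to be placed. The chosen plan ends two steps after its key step.

Key step: step 11

Assumption: 24 is drawn as one enol form of a β-tricarbonyl array. The enol forms interconvert freely, so the hydrolysis product of 22 is taken as identical with the drawn tautomer.

## Steps

Step 1
Reactants: 1 (S)-4-benzyl-1,3-oxazolidin-2-one; 2 3-methylbut-2-enoyl chloride
Product: 4 (S)-4-benzyl-3-(3-methylbut-2-enoyl)-1,3-oxazolidin-2-one, via lithium oxazolidinide 3 (not isolated)
Conditions: n-BuLi, THF, −78 °C; then 2, −78 to 0 °C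
Reagents that add atoms: none
Why: N-acylation of a lithiated oxazolidinone with an acid chloride is the standard entry to Evans imides; no stereocentre is touched.

Step 2
Reactants: 4 (S)-4-benzyl-3-(3-methylbut-2-enoyl)-1,3-oxazolidin-2-one; 5 1-bromo-3-methylbut-2-ene (prenyl bromide)
Product: 7 (S)-4-benzyl-3-[(2S)-5-methyl-2-(prop-1-en-2-yl)hex-4-enoyl]-1,3-oxazolidin-2-one, via sodium dienolate 6 (not isolated)
Conditions: NaN(SiMe3)2, THF, −78 °C; then 5, −78 to −40 °C; cold buffered quench
Reagents that add atoms: none
Why: Deconjugative Evans alkylation: γ-deprotonation of the s-cis enoyl imide gives the chelated Z-dienolate 6, which reacts at its α-carbon with the allylic bromide on the face opposite the benzyl group. The (S)-auxiliary thus sets the 2S centre, and the double bond moves into the isopropenyl position.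

Step 3
Reactants: 7 (S)-4-benzyl-3-[(2S)-5-methyl-2-(prop-1-en-2-yl)hex-4-enoyl]-1,3-oxazolidin-2-one
Product: 8 (S)-lavandulol [(2S)-5-methyl-2-(prop-1-en-2-yl)hex-4-en-1-ol]
Conditions: LiBH4, Et2O/THF, 0 °C
Reagents that add atoms: none
Why: Reductive cleavage of an N-acyl oxazolidinone with borohydride goes straight to the alcohol without a free aldehyde stage, so the allylic α-centre is not epimerised and the alkenes are inert.

Step 4
Reactants: 8 (S)-lavandulol
Product: 9 (3S)-3-(iodomethyl)-2,6-dimethylhepta-1,5-diene [(S)-lavandulyl iodide]
Conditions: I2, PPh3, imidazole, CH2Cl2, 0 °C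
Reagents that add atoms: iodine, II
Why: Appel-type iodination of a primary alcohol under buffered conditions; substitution takes place at CH2, so the neighbouring stereocentre is untouched.

Step 5
Reactants: 10 benzene-1,3,5-triol (phloroglucinol); 11 (E)-2-methylbut-2-enoyl chloride (tigloyl chloride)
Product: 12 (E)-2-methyl-1-(2,4,6-trihydroxyphenyl)but-2-en-1-one
Conditions: AlCl3 (3.5 equiv), CH2Cl2/PhNO2, 0 °C to rt; cold dilute HCl work-up
Reagents that add atoms: none
Why: Friedel–Crafts C-acylation of phloroglucinol; the three ring positions are equivalent and the first acyl group deactivates the ring toward a second. Low temperature and a cold acidic work-up are meant to keep the enone open.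

Step 6
Reactants: 12 (E)-2-methyl-1-(2,4,6-trihydroxyphenyl)but-2-en-1-one; 13 3-phenylprop-2-ynal
Product: 14 (4R)-5,7-dihydroxy-6-[(E)-2-methylbut-2-enoyl]-4-phenyl-3,4-dihydrochromen-2-one
Conditions: aminoindanol-derived N-mesityl triazolium chloride (10 mol %), toluene/THF, 40 °C
Reagents that add atoms: none
Why: Carbene-catalysed redox activation of the ynal gives a cinnamoyl azolium, which takes up the unchelated acidic 4-OH of 12, forms the C–C bond at the adjacent ring carbon (Coates–Claisen-type annulation known for naphthols and stable enols) and lactonises with release of the catalyst. The two free ring carbons of 12 are equivalent, so only one constitution can result. C4 is set by the catalyst, of which both antipodes are commercial and the one giving 4R is used.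

Step 7
Reactants: 14 (4R)-5,7-dihydroxy-6-[(E)-2-methylbut-2-enoyl]-4-phenyl-3,4-dihydrochromen-2-one
Product: 15 (4R,7S,8R)-5-hydroxy-7,8-dimethyl-4-phenyl-3,4,7,8-tetrahydropyrano[3,2-g]chromene-2,6-dione
Conditions: (−)-quinine (20 mol %), PhCl, 15–25 °C
Reagents that add atoms: none
Why: Cinchona-alkaloid-catalysed intramolecular oxa-Michael addition of an o-tigloylphenol, the known route to cis-2,3-dimethylchromanones: the catalyst selects the enone face (8R with quinine in this series), and protonation of the enolate inside the ion pair gives the kinetic cis isomer (7S). The 7-OH next to the unsubstituted ring carbon should add in preference to the 5-OH, which is flanked by C4a and C4 and stays behind as the chelated hydroxyl.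

Step 8
Reactants: 15 (4R,7S,8R)-5-hydroxy-7,8-dimethyl-4-phenyl-3,4,7,8-tetrahydropyrano[3,2-g]chromene-2,6-dione
Product: 16 (4R,7S,8R)-5-hydroxy-10-iodo-7,8-dimethyl-4-phenyl-3,4,7,8-tetrahydropyrano[3,2-g]chromene-2,6-dione
Conditions: N-iodosuccinimide (1.05 equiv), CF3CO2H (cat.), MeCN, 0 °C to rt, dark
Reagents that add atoms: N-iodosuccinimide, O=C1CCC(=O)N1I
Why: Electrophilic aromatic iodination; C10 is the only free position of ring A and is para to the 5-OH and ortho to two ring oxygens. The mildly acidic medium does not affect C7, and no alkene is present yet.

Step 9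
Reactants: 9 (S)-lavandulyl iodide; 16 (4R,7S,8R)-5-hydroxy-10-iodo-7,8-dimethyl-4-phenyl-3,4,7,8-tetrahydropyrano[3,2-g]chromene-2,6-dione
Product: 18 (4R,7S,8R)-5-hydroxy-7,8-dimethyl-10-[(2R)-5-methyl-2-(prop-1-en-2-yl)hex-4-enyl]-4-phenyl-3,4,7,8-tetrahydropyrano[3,2-g]chromene-2,6-dione, via lavandulylzinc iodide 17 (not isolated)
Conditions: 9, Zn dust, LiCl, THF, 40 °C; then slow addition to 16, Pd(OAc)2 (3 mol %), SPhos (6 mol %), THF, 25 °C
Reagents that add atoms: none
Why: Negishi coupling of a primary alkylzinc halide with an aryl iodide on zerovalent palladium carrying a bulky biaryl phosphine, a catalyst type that couples di-ortho-substituted halides, suppresses β-hydride elimination and tolerates a phenolic OH when the zinc reagent is added slowly. Zinc insertion and transmetalation occur at CH2, so C2' keeps its arrangement (the descriptor changes from S to R by priority only); lactone and ketone are inert to the organozinc.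

Step 10
Reactants: 18 (4R,7S,8R)-5-hydroxy-7,8-dimethyl-10-[(2R)-5-methyl-2-(prop-1-en-2-yl)hex-4-enyl]-4-phenyl-3,4,7,8-tetrahydropyrano[3,2-g]chromene-2,6-dione; 19 3-methylbut-2-en-1-ol
Product: 20 (4R,7S,8R)-7,8-dimethyl-5-(3-methylbut-2-enyloxy)-10-[(2R)-5-methyl-2-(prop-1-en-2-yl)hex-4-enyl]-4-phenyl-3,4,7,8-tetrahydropyrano[3,2-g]chromene-2,6-dione
Conditions: 19, PPh3, diisopropyl azodicarboxylate, toluene, 0 °C to rt
Reagents that add atoms: none
Why: Mitsunobu etherification, the known neutral way to prenylate the chelated 5-OH of chromanones and flavanones that carry an aryl ester elsewhere. It is the only hydroxyl in 18, and the absence of free base spares C7 and ring C.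

Step 11
Reactants: 20 (4R,7S,8R)-7,8-dimethyl-5-(3-methylbut-2-enyloxy)-10-[(2R)-5-methyl-2-(prop-1-en-2-yl)hex-4-enyl]-4-phenyl-3,4,7,8-tetrahydropyrano[3,2-g]chromene-2,6-dione
Product: 22 (4R,7S,8R,10S)-7,8-dimethyl-10-(3-methylbut-2-enyl)-10-[(2R)-5-methyl-2-(prop-1-en-2-yl)hex-4-enyl]-4-phenyl-3,4,7,8-tetrahydropyrano[3,2-g]chromene-2,5,6(10H)-trione, via blocked dienone 21 (not isolated)
Conditions: Eu(fod)3 (15 mol %; fod = 6,6,7,7,8,8,8-heptafluoro-2,2-dimethyloctane-3,5-dionate), PhCl, 80 °C, Ar, dark
Reagents that add atoms: none
Why: Proposed new method: chelation of the trivalent europium centre by O5 and the C6 carbonyl oxygen loosens the O5–CH2 bond, and a first aromatic Claisen shift moves the allyl unit to C4a, the electron-rich alkyl-bearing ortho carbon (the other ortho carbon, C5a, carries the acyl group and is not attacked in this series), to give the blocked 2,4-dienone 21. Since C4a has no hydrogen, 21 cannot enolise and goes on by a Cope shift across C10a=C10, which puts an uninverted prenyl group on C10 and leaves the cross-conjugated dienone 22. The closest known reaction is the Eu(fod)3-catalysed Claisen–Cope migration of 5-O-prenyl flavanones and chromanones to their 8-prenyl isomers; new is that both the relay carbon and the terminus are substituted, so that the sequence ends in a dearomatised ring. No ring is closed. C10 is the only lasting new stereocentre: both shifts are suprafacial chair processes, so the allyl unit stays on the face over which it first folds, and that face is dictated by C4, whose phenyl group is held quasi-axial in ring C by the peri oxygen O5 and blocks the opposite face directly beside C4a. With 4R this places prenyl anti to phenyl, which is 10S as in 24; the transient centre C4a of 21 is set by the same contact and disappears again. The step needs site selectivity, face selectivity and a favourable equilibrium; the last is secured by the doubly acceptor-substituted enol ether C5a=C9a–O9 of 22, by the low resonance energy of a phloroglucinol ring and by release of the crowding in hexasubstituted 20. Neither 20 nor 22 has a free OH group, so the Lewis acid cannot close chromans on the alkenes, and the neutral medium spares the cis pair C7/C8.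

Step 12
Reactants: 22 (4R,7S,8R,10S)-7,8-dimethyl-10-(3-methylbut-2-enyl)-10-[(2R)-5-methyl-2-(prop-1-en-2-yl)hex-4-enyl]-4-phenyl-3,4,7,8-tetrahydropyrano[3,2-g]chromene-2,5,6(10H)-trione
Product: 24 (3R)-3-[(2R,3S,8S)-5-hydroxy-2,3-dimethyl-8-(3-methylbut-2-enyl)-8-[(2R)-5-methyl-2-(prop-1-en-2-yl)hex-4-enyl]-4,7-dioxo-3,4,7,8-tetrahydro-2H-chromen-6-yl]-3-phenylpropanoic acid (CNP0150579.4), via dilithium salt 23 (not isolated)
Conditions: LiOH (2.2 equiv), THF/H2O, 0 °C; then 1 M HCl to pH 4, 0 °C
Reagents that add atoms: lithium hydroxide, [Li+].[OH-]
Why: The enol ester of 22 is a vinylogous anhydride and is by far the most electrophilic carbonyl, so cold dilute hydroxide opens ring C only. In dianion 23 the C6 ketone is part of a delocalised tricarbonyl anion, which lowers the acidity of C7–H and protects the cis pair; brief mild acidification gives the chelated enol tautomer 24 without closing chromans.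

## Compound list

1 | (S)-4-benzyl-1,3-oxazolidin-2-one | O=C1OC[C@H](Cc2ccccc2)N1 | starting material
2 | 3-methylbut-2-enoyl chloride | CC(C)=CC(=O)Cl | starting material
3 | lithium salt of 1 | [Li+].O=C1OC[C@H](Cc2ccccc2)[N-]1 | intermediate
4 | (S)-4-benzyl-3-(3-methylbut-2-enoyl)-1,3-oxazolidin-2-one | O=C1OC[C@H](Cc2ccccc2)N1C(=O)C=C(C)C | intermediate
5 | 1-bromo-3-methylbut-2-ene | CC(C)=CCBr | starting material
6 | sodium Z-dienolate of 4 | [Na+].[O-]/C(=C\C(C)=C)N1[C@@H](Cc2ccccc2)COC1=O | intermediate
7 | (S)-4-benzyl-3-[(2S)-5-methyl-2-(prop-1-en-2-yl)hex-4-enoyl]-1,3-oxazolidin-2-one | O=C1OC[C@H](Cc2ccccc2)N1C(=O)[C@@H](CC=C(C)C)C(C)=C | intermediate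
8 | (S)-lavandulol | C=C(C)[C@H](CC=C(C)C)CO | intermediate
9 | (3S)-3-(iodomethyl)-2,6-dimethylhepta-1,5-diene | C=C(C)[C@H](CC=C(C)C)CI | intermediate
10 | benzene-1,3,5-triol | Oc1cc(O)cc(O)c1 | starting material
11 | (E)-2-methylbut-2-enoyl chloride | C/C=C(\C)C(=O)Cl | starting material
12 | (E)-2-methyl-1-(2,4,6-trihydroxyphenyl)but-2-en-1-one | C/C=C(\C)C(=O)c1c(O)cc(O)cc1O | intermediate
13 | 3-phenylprop-2-ynal | O=CC#Cc1ccccc1 | starting material
14 | (4R)-5,7-dihydroxy-6-[(E)-2-methylbut-2-enoyl]-4-phenyl-3,4-dihydrochromen-2-one | O=C1C[C@H](c2ccccc2)c2c(O1)cc(O)c(C(=O)/C(C)=C/C)c2O | intermediate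
15 | (4R,7S,8R)-5-hydroxy-7,8-dimethyl-4-phenyl-3,4,7,8-tetrahydropyrano[3,2-g]chromene-2,6-dione | O=C1C[C@H](c2ccccc2)c2c(O1)cc3O[C@H](C)[C@H](C)C(=O)c3c2O | intermediate
16 | 10-iodo derivative of 15 | O=C1C[C@H](c2ccccc2)c2c(O1)c(I)c3O[C@H](C)[C@H](C)C(=O)c3c2O | intermediate
17 | (S)-lavandulylzinc iodide | C=C(C)[C@H](CC=C(C)C)C[Zn]I | intermediate
18 | 10-[(2R)-lavandulyl] derivative of 15 | O=C1C[C@H](c2ccccc2)c2c(O1)c(C[C@@H](CC=C(C)C)C(C)=C)c3O[C@H](C)[C@H](C)C(=O)c3c2O | intermediate
19 | 3-methylbut-2-en-1-ol | CC(C)=CCO | starting material
20 | 5-O-prenyl ether of 18 | O=C1C[C@H](c2ccccc2)c2c(O1)c(C[C@@H](CC=C(C)C)C(C)=C)c3O[C@H](C)[C@H](C)C(=O)c3c2OCC=C(C)C | intermediate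
21 | (4R,4aR,7S,8R)-4a-(2-methylbut-3-en-2-yl) 2,4-dienone, 2,5,6(4aH)-trione | O=C1C[C@H](c2ccccc2)[C@]2(C(C)(C)C=C)C(=O)C3=C(O[C@H](C)[C@H](C)C3=O)C(C[C@@H](CC=C(C)C)C(C)=C)=C2O1 | intermediate
22 | (4R,7S,8R,10S)-10-prenyl-10-[(2R)-lavandulyl] enol lactone, 2,5,6(10H)-trione | O=C1C[C@H](c2ccccc2)C2=C(O1)[C@@](CC=C(C)C)(C[C@@H](CC=C(C)C)C(C)=C)C3=C(C2=O)C(=O)[C@@H](C)[C@@H](C)O3 | intermediate
23 | dilithium carboxylate enolate of 24 | [Li+].[Li+].C=C(C)[C@H](CC=C(C)C)C[C@]1(CC=C(C)C)C(=O)C([C@H](CC(=O)[O-])c2ccccc2)=C([O-])C2=C1O[C@H](C)[C@H](C)C2=O | intermediate
24 | CNP0150579.4 | C=C(C)[C@H](CC=C(C)C)C[C@]1(CC=C(C)C)C(=O)C([C@H](CC(=O)O)c2ccccc2)=C(O)C2=C1O[C@H](C)[C@H](C)C2=O | target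

## Step count and least certain steps

Total step count: 12. Longest linear sequence: 8 steps (steps 5–12 from 10, or steps 1–4 and 9–12 from 1).

**Step 11 (key step).**
- The first shift has to build a quaternary carbon beside C4. If it is too slow, Lewis-acid ionisation of the allyl–oxygen bond may take over. That would mean loss of the face relay, loss of the prenyl group, or return to oxygen.
- The equilibrium could also lie on the ether side, and prolonged heating could epimerise C7.
- Fallback, by known chemistry: it sets out from phenol 18 and comes back at 22. Compound 18 is submitted to an intermolecular palladium-catalysed allylic dearomatisation with methyl 3-methylbut-2-enyl carbonate, Pd2(dba)3 and the chiral (R,R)- or (S,S)-DACH-phenyl bisphosphine in CH2Cl2. The phenoxide attacks the less hindered terminus of the π-prenyl complex through C10, para to O5. The face is then chosen by the ligand instead of by C4, and the C10 epimers are separated. This fallback makes no new compound (F0).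

**Step 7.**
- The flanked 5-OH may compete with the 7-OH.
- Reversible addition may erode the cis arrangement.
- The catalyst may be mismatched with C4.
- Fallback: it sets out from 12 and comes back at 15. Ring B is closed first, where both ortho hydroxyls are equivalent, giving (2R,3S)-5,7-dihydroxy-2,3-dimethylchroman-4-one F1 under the same alkaloid catalysis. The carbene annulation with 13 is then run on F1. The question of which oxygen adds is exchanged for the question of which ring carbon is attacked. Compound 15 is separated from the angular lactone (2R,3S,10R)-5-hydroxy-2,3-dimethyl-10-phenyl-2,3,9,10-tetrahydropyrano[2,3-f]chromene-4,8-dione F2.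

**Step 6.**
- The acyl group lowers the nucleophilicity of the ring.
- A second annulation may follow the first.
- The basic carbene may trigger unselective closure of the enone.
- Enantiocontrol on this phenol is untested.
- Fallback: it sets out from 12 and comes back at 14. Iminium catalysis replaces acyl azolium catalysis. Cinnamaldehyde and diphenylprolinol trimethylsilyl ether give, by Friedel–Crafts alkylation and hemiacetal closure, the lactol (4R)-2,5,7-trihydroxy-6-[(E)-2-methylbut-2-enoyl]-4-phenylchroman F3, which is oxidised to 14 with Ag2CO3 on Celite.

**Step 9.**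
- The phenol may protonate the organozinc.
- Coupling at the di-ortho-substituted iodide may be slow.
- β-Hydride elimination with chain isomerisation would erode C2'.
- Fallback: it sets out from 16 and comes back at 20. The acidic proton is removed from the problem by making the ether first. Mitsunobu reaction of 16 with 19 gives the iodo prenyl ether F4, which is then coupled with 17 under the same type of catalyst and worked up as soon as the iodide is consumed, so that ionisation of the allyl ether by palladium stays slow.

**Step 5.**
- Acid-induced closure of the enone onto an ortho hydroxyl would give racemic chromanone before the asymmetric step.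
- Over-acylation is also possible.
- Fallback: it sets out from 10 and comes back at 12. Electrophilic acylation is replaced by anionic acylation. Compound 10 is converted with chloromethyl methyl ether and i-Pr2NEt into 1,3,5-tris(methoxymethoxy)benzene F5. This is lithiated with n-BuLi between two ether groups and acylated with N-methoxy-N-methyl-(E)-2-methylbut-2-enamide to give the protected ketone F6, which is deprotected with dilute HCl in MeOH at low temperature.

## Further compounds

F0 | step 11 | none | none
F1 | step 7 | (2R,3S)-5,7-dihydroxy-2,3-dimethylchroman-4-one | Oc1cc(O)c2C(=O)[C@@H](C)[C@@H](C)Oc2c1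
F2 | step 7 | (2R,3S,10R)-5-hydroxy-2,3-dimethyl-10-phenyl-2,3,9,10-tetrahydropyrano[2,3-f]chromene-4,8-dione | O=C1C[C@H](c2ccccc2)c2c(O1)cc(O)c3C(=O)[C@@H](C)[C@@H](C)Oc23
F3 | step 6 | (4R)-2,5,7-trihydroxy-6-[(E)-2-methylbut-2-enoyl]-4-phenylchroman | OC1C[C@H](c2ccccc2)c2c(O1)cc(O)c(C(=O)/C(C)=C/C)c2O
F4 | step 9 | (4R,7S,8R)-10-iodo-7,8-dimethyl-5-(3-methylbut-2-enyloxy)-4-phenyl-3,4,7,8-tetrahydropyrano[3,2-g]chromene-2,6-dione | O=C1C[C@H](c2ccccc2)c2c(O1)c(I)c3O[C@H](C)[C@H](C)C(=O)c3c2OCC=C(C)C
F5 | step 5 | 1,3,5-tris(methoxymethoxy)benzene | COCOc1cc(OCOC)cc(OCOC)c1
F6 | step 5 | (E)-2-methyl-1-[2,4,6-tris(methoxymethoxy)phenyl]but-2-en-1-one | C/C=C(\C)C(=O)c1c(OCOC)cc(OCOC)cc1OCOC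
A1 | alternative 1 | (3R)-3-[(2R,3S)-5,7-dihydroxy-2,3-dimethyl-8-[(2R)-lavandulyl]-4-oxochroman-6-yl]-3-phenylpropanoic acid | OC(=O)C[C@H](c1ccccc1)c1c(O)c(C[C@@H](CC=C(C)C)C(C)=C)c2O[C@H](C)[C@H](C)C(=O)c2c1O
A2 | alternative 1 | epimer of 24 at the quaternary carbon | C=C(C)[C@H](CC=C(C)C)C[C@@]1(CC=C(C)C)C(=O)C([C@H](CC(=O)O)c2ccccc2)=C(O)C2=C1O[C@H](C)[C@H](C)C2=O
A3 | alternative 2 | 3,5-dihydroxy-6-[(2R)-lavandulyl]-6-prenylcyclohexa-2,4-dien-1-one | C=C(C)[C@H](CC=C(C)C)CC1(CC=C(C)C)C(=O)C=C(O)C=C1O
A4 | alternative 2 | (4R,8S)-7-hydroxy-8-[(2R)-lavandulyl]-8-prenyl-4-phenyl-3,4-dihydrochromene-2,5(8H)-dione | O=C1C[C@H](c2ccccc2)C2=C(O1)[C@@](CC=C(C)C)(C[C@@H](CC=C(C)C)C(C)=C)C(O)=CC2=O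
A5 | alternative 3 | (3R)-2,2-dimethyl-3-(3-methylbut-2-enyl)chroman-5,7-diol | CC1(C)Oc2cc(O)cc(O)c2C[C@H]1CC=C(C)C
A6 | alternative 3 | 5-hydroxy-2,2-dimethyl-3,4a-bis(3-methylbut-2-enyl)-3,4-dihydro-2H-chromen-7(4aH)-one, 3,4a-trans | CC1(C)OC2=CC(=O)C=C(O)[C@@]2(CC=C(C)C)C[C@H]1CC=C(C)C
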